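# The target by a tropolone ether [6+4] cycloaddition: synthesis design

## The problem

The target is a germacranolide: one ten-membered carbocycle (C1–C10) carrying seven stereocentres on eight adjacent ring atoms, an α-methylene-γ-lactone (C11–C13) trans-fused across C7–C8, esters at C6 (isobutyrate) and C9 (angelate), a C2 carbinol, a C5 ketone and a tertiary C10 carbinol bearing the C14 methyl. With the ring drawn flat and numbered clockwise (β toward the viewer), the array is 2β-OH, 4α-CH3, 6β-O, 7α-C11, 8β-O, 9α-O, 10β-OH, so C6 to C10 alternate all the way round. A synthesis must close a ten-membered ring, which direct cyclisation does poorly, and must set this alternating array, which a floppy medium ring controls badly. C4 and C10 lie across the ring from each other and cannot influence one another in an open chain, whereas C6–C9 are contiguous and can be relayed from one another on a rigid scaffold; C2 is remote from all of them. The fragile parts are the exocyclic enoate (Michael and radical acceptor, reducible), the (Z)-angelate (isomerises to the tiglate with base, nucleophiles or radicals) and the C5 ketone, whose α-centres C4 and C6 can epimerise. The enabling feature is that C10 (oxygen plus the one-carbon substituent C14) and the carbonyl carbon C5 face each other with four ring atoms on either side. A C14–C5 bond therefore turns the monocycle into a bicyclo[4.4.1]undecan-11-one with a 2-oxygenated butene bridge (C1–C4) and a butadiene bridge (C6–C9), which is the [6+4] adduct of a 2-alkoxytropone and a 2-silyloxypenta-1,3-diene.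

## Retrosynthesis

**Esters and masked groups (40 ⇒ 39 ⇒ 36 ⇒ 35 ⇒ 33).** The last bonds cut are the two O–CH2Ar bonds of bis-ether 39, the C9–O acyl bond (alcohol 36 plus angelic acid 37) and the silyl ether of 35. The C11=C13 double bond is traced to a C13–N bond in the dimethylaminomethyl lactone 33. Installing the enoate or the angelate earlier would expose them to the hydride, stannane and amide-base steps needed elsewhere. Precursor 33 has every ring stereocentre but neither sensitive olefin. The forward steps must acylate without Z→E isomerisation and eliminate without strong base.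

**C14 and the C5–C14 bond (33 ⇒ 32 ⇒ 31 ⇒ 30 ⇒ 29 ⇒ 28).** The C14 methyl is traced through iodide 32 and alcohol 31 to aldehyde 30. Aldehyde and C5 ketone together are the retron of a glycol cleavage, so the C5–C14 bond is reconnected in diol 29, which comes from α-ketol 28. Cleaving the α-ketol 28 directly with Pb(OAc)4 would leave C14 as a carboxyl that cannot be reduced beside the C5 ketone. A Baeyer–Villiger oxidation of the bridge would migrate the alkoxy-bearing C10 and cut the wrong bond. This step converts the monocycle into a rigid bicycle, and the C5 ketone and C14 methyl become one carbonyl bridge. The forward sequence needs selective reduction of a hindered bridging ketone and of an aldehyde beside a ketone.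

**Lactone (28 ⇒ 25 ⇒ 24 ⇒ 22 ⇒ 19).** Cut in turn are C11–C13 (Mannich), the C8–O lactone bond together with the C9 hydroxyl (epoxide opening by the carboxyl), and C7–C11 (Ireland–Claisen rearrangement of the C9 acetate 19). Conjugate addition to a C9 enone followed by C8 oxidation and C9 reduction would need two reagents to enter from the shielded inner face of the bicycle. Plain enolate alkylation at C7 would leave C8 without oxygen. The sigmatropic route uses the C9 oxygen twice: it transfers its configuration to C7, and the oxygen is returned to C9 by epoxidation of the shifted olefin. Precursor 19 has no side chain. The forward steps need selective enolisation of an acetate beside an isobutyrate, outer-face epoxidation and a trans lactone closure.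

**C5 and C6 oxygens (19 ⇒ 17 ⇒ 16 ⇒ 14 ⇒ 11).** The two ester bonds, the C6–H bond (ketone reduction) and the C5–O bond (Rubottom oxidation) are removed, leading to hydroxy enone 11. The bridging ketone cannot enolise toward C5, since that would be a trans double bond in a seven-membered ring. The C6 ketone can, because the C5=C6 bond is trans only in the ten-membered ring. The C5 hydroxyl later supplies the ketone oxygen and the handle for the cleavage. In 11 the C6 and C9 oxygens are already differentiated as ketone and alcohol.

**1,4-Dioxygenation (11 ⇒ 10 ⇒ 9).** Both C–O bonds at C6 and C9 are cut back to the diene of 9 through endoperoxide 10. Stepwise epoxidation or dihydroxylation would give 1,2-patterns and regiochemical problems. Singlet oxygen delivers both oxygens to one face, and the Kornblum–DeLaMare rearrangement tells them apart. Required are attack on the outer diene face and removal of H6 rather than H9.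

**C2 carbinol (9 ⇒ 8 ⇒ 7 ⇒ 6).** The C2 ether and the C2–H bond are removed; ketone 7 is the hydrolysis product of the silyl enol ether in adduct 6. The bicycle must direct hydride to the outer face of the saturated bridge.

**The ring (6 ⇒ 3 + 5).** The C1–C10 and C4–C5 bonds are cut in a retro-[6+4] step. The other closures considered below each form one bond of a long chain that already carries most stereocentres. This cut removes two bonds, two rings and three stereocentres at once and leads to two achiral partners. The forward step must be periselective, regioselective, exo and enantioselective.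

**Partners (3 ⇒ 1 + 2; 5 ⇒ 4).** The tropone ether 3 comes from tropolone 1 and 4-methoxybenzyl chloride 2, and the diene 5 from (E)-pent-3-en-2-one 4, one step each.

## Roads not taken

**Alternative 1:** The cut is the C5–C6 bond. An open-chain alkenyl iodide aldehyde A2 would be closed by CrCl2 with catalytic NiCl2 (Nozaki–Hiyama–Kishi) to the ten-membered allylic alcohol A1, whose C5 methylene masks the ketone.
- Merits: the coupling is a proven way to close medium rings and tolerates esters and acetals. It creates the C6 carbinol in the same step, and the masked ketone protects C4 from epimerisation.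
- Weak points: A2 needs C2, C4, C7, C8, C9 and C10 set one by one in an acyclic chain before any ring exists. The C6 configuration would be decided in a ten-membered transition state that is hard to predict. The final ozonolysis of the C5 methylene must precede the lactone methylene, which then has to be made beside a ketone.
- Comparison: as a ring-forming event this road is better precedented than the chosen one. The chosen plan offsets this with a two-step entry to a bicycle that already holds the ring and three stereocentres and that relays the rest, at the price of five steps to cut the bridge.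

**Alternative 2:** The cut is C2–C3, with C5–C10 reconnected. A carbohydrate-derived 1,2-dialkenylcyclohexanol A4 would undergo an anionic oxy-Cope rearrangement (KH, 18-crown-6) to the ten-membered ketone A3.
- Merits: the reaction is reliable and irreversible and delivers the C5 ketone directly. The chair transition state transfers chirality to C2, and the chiral pool supplies C6–C9.
- Weak points: the target has no C1=C10 olefin. Its hydration to the C10 tertiary carbinol would set C10 late, on a flexible ring and next to C9, with no obvious control. A4 has two adjacent fully substituted carbons on a heavily oxygenated cyclohexane, and C4 is left to an enolate protonation.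
- Comparison: ring formation is safer here than in the chosen plan. The chosen plan fixes C10, with its oxygen and its methyl carbon, in the ring-forming step itself and needs no carbohydrate-to-carbocycle sequence.

**Alternative 3:** The cut is C9–C10. The keto aldehyde A6 would be closed by SmI2 (THF, t-BuOH) in a ketyl–ketone pinacol coupling to the 9,10-diol A5.
- Merits: one step makes the ring and both carbinol centres in the most densely oxygenated region, and such closures are known for medium rings.
- Weak points: the required relative configuration of the diol is not the one that chelation usually delivers. The aldehyde carries an α-alkoxy group that SmI2 can cleave reductively. The chain must again be built with five stereocentres and five protecting groups, and the closure must overcome transannular strain.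
- Comparison: this road sets C9 at the ring closure, which the chosen plan does only later by epoxidation. The chosen plan avoids the long acyclic precursor and the high-dilution closure and has a rigid scaffold for C6–C9.

Key step: step 3

## Route

Remarks:
- Germacrane numbering and the α/β convention defined above are used for all intermediates; C14 is α at C5 and C10 in the bicycles.
- C11 in 28–34 and C14 in 29 are formed as epimer mixtures and left unspecified, since both centres are destroyed later.
- The sense of induction of the pybox ligand must be assigned on 6. The (S,S) ligand is written; its antipode is equally available.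

Step 1
Reactants: 1 tropolone; 2 4-methoxybenzyl chloride
Product: 3 2-[(4-methoxybenzyl)oxy]cyclohepta-2,4,6-trien-1-one
Conditions: K2CO3, Bu4NI (cat.), DMF, 60 °C
Reagents that add atoms: none
Why: Williamson O-alkylation of the tropolonate anion; its two oxygens are equivalent, so a single ether forms.

Step 2
Reactants: 4 (E)-pent-3-en-2-one
Product: 5 (E)-2-(tert-butyldimethylsilyloxy)penta-1,3-diene
Conditions: t-BuMe2SiOTf, Et3N, Et2O, 0 °C
Reagents that add atoms: tert-butyldimethylsilyl trifluoromethanesulfonate, CC(C)(C)[Si](C)(C)OS(=O)(=O)C(F)(F)F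
Why: Soft enolisation removes a proton of the methyl group, the kinetic α′ site of the enone, and gives the cross-conjugated 2-silyloxydiene with the (E)-olefin intact.

Step 3
Reactants: 3 2-[(4-methoxybenzyl)oxy]cyclohepta-2,4,6-trien-1-one; 5 (E)-2-(tert-butyldimethylsilyloxy)penta-1,3-diene
Product: 6 (1S,6R,7S)-9-(tert-butyldimethylsilyloxy)-1-[(4-methoxybenzyl)oxy]-7-methylbicyclo[4.4.1]undeca-2,4,8-trien-11-one (bicyclic C1, C6, C7, C9, C11 = germacrane C10, C5, C4, C2, C14)
Conditions: [Cu((S,S)-Ph-pybox)](SbF6)2 (10 mol %; Ph-pybox = 2,6-bis(4-phenyl-4,5-dihydrooxazol-2-yl)pyridine), 4 Å molecular sieves, CH2Cl2, −78 → −40 °C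
Reagents that add atoms: none
Why: Proposed new method: the ether and carbonyl oxygens of 3 should chelate divalent copper in a five-membered ring, as α-alkoxy aldehydes do in pybox–copper Mukaiyama reactions, which lowers the tropone LUMO so that diene 5 adds across the two carbons flanking the carbonyl in a thermally allowed suprafacial ten-electron [6+4] cycloaddition (or its stepwise Mukaiyama–Michael/ring-closure equivalent). The closest known reactions are the thermal exo-selective [6+4] cycloadditions of tropone with acyclic dienes and 2-silyloxydienes, which are racemic, and Lewis-acid activation of tropones in [4+2] and [8+2] modes. Each new σ bond (C1–C10 and C4–C5) closes one seven-membered ring onto the carbonyl carbon C14, so the bicyclo[4.4.1]undecane and its ten-membered perimeter arise in one event. C4 is set relative to C5 and C10 by the exo transition state together with the (E)-geometry of 5, which puts the methyl group on the bridge face that looks toward C14. C10 and C5 are set in the absolute sense by the catalyst: with the substrate in an equatorial and the apical site of square-pyramidal copper, one phenyl group of the tridentate ligand covers a whole face of the tropone, so both termini are reached from the same open face (Re at the alkoxy-bearing carbon for 10S), whereas a two-fold symmetric bidentate bis(oxazoline) would shield opposite faces at the two termini. Regiochemistry rests on the CH2 terminus of 5, which has the largest HOMO coefficient, bonding to the alkoxy-bearing carbon, the oxocarbenium-like position at which nucleophiles attack 2-alkoxytropones. Periselectivity over the [4+2] and [8+2] modes rests on the exo geometry, in which the s-cis diene spans the two α-carbons, and is the main uncertainty.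

Step 4
Reactants: 6 [6+4] adduct
Product: 7 bicyclic 2,14-dione (10β-OPMB, 4α-methyl, C6=C7–C8=C9 diene)
Conditions: HF·pyridine, THF, 0 °C
Reagents that add atoms: none
Why: Fluoride-assisted protodesilylation of the silyl enol ether releases the C2 ketone; C4 is β to it and cannot epimerise, and the benzyl-type ether and the diene are inert.

Step 5
Reactants: 7 bicyclic 2,14-dione
Product: 8 2β-hydroxy-14-ketone
Conditions: LiBH(s-Bu)3, THF, −78 °C; aq NH4Cl
Reagents that add atoms: none
Why: Substrate-controlled ketone reduction: the bulky hydride should reach C2 from the outer face of the saturated bridge, because the inner face looks into the cleft over the diene bridge, and this sets the 2β carbinol. The bridging C14 ketone, flanked by a quaternary and a tertiary carbon, is left at −78 °C.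

Step 6
Reactants: 8 2β-hydroxy-14-ketone; 2 4-methoxybenzyl chloride
Product: 9 2β,10β-bis(4-methoxybenzyl) ether
Conditions: NaH, Bu4NI (cat.), DMF, 0 °C → rt
Reagents that add atoms: none
Why: Williamson etherification; the second 4-methoxybenzyl ether lets both hydroxyls be released in one final oxidation, and pointing into the cleft it further blocks the inner face of the diene.

Step 7
Reactants: 9 2β,10β-bis(4-methoxybenzyl) ether
Product: 11 9α-hydroxy-7-en-6-one, via 6α,9α-endoperoxide 10 (not isolated)
Conditions: O2, tetraphenylporphyrin (cat.), visible light, CH2Cl2, 0 °C; then Et3N (cat.), 0 °C → rt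
Reagents that add atoms: dioxygen, O=O
Why: [4+2] cycloaddition of singlet oxygen to the cisoid diene from its outer face, since C1 and C4 stand perpendicular over the inner face of the diene termini and the C2 ether fills the cleft; this sets 9α. Kornblum–DeLaMare rearrangement follows: the amine removes H6, the more accessible peroxide α-hydrogen (H9 lies against the quaternary C10 and its ether), giving the C6 enone and the C9 carbinol.

Step 8
Reactants: 11 9α-hydroxy-7-en-6-one
Product: 14 5β,9α-dihydroxy-7-en-6-one, via silyl dienol ether 12 (not isolated), via silyloxy ketone 13 (not isolated)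
Conditions: Me3SiOTf, Et3N, CH2Cl2, 0 °C; mCPBA (3-chloroperbenzoic acid), −20 °C; aq HCl, THF
Reagents that add atoms: 3-chloroperbenzoic acid, OOC(=O)c1cccc(Cl)c1 (oxygen on C5); trimethylsilyl trifluoromethanesulfonate, C[Si](C)(C)OS(=O)(=O)C(F)(F)F (silyl groups of 12 and 13 only)
Why: Rubottom oxidation: the enone can enolise only toward C5, and the C5=C6 enol ether is an allowed bridgehead olefin because it is trans in the ten-membered ring, whereas the bridging ketone cannot enolise toward C5 (Bredt's rule). The peracid attacks the only exposed lobe at C5, so the hydroxyl takes the place of H5; acid work-up removes both silyl groups.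

Step 9
Reactants: 14 5β,9α-dihydroxy-7-en-6-one; 15 acetic anhydride
Product: 16 9α-acetoxy-5β-hydroxy-7-en-6-one
Conditions: pyridine, DMAP (4-dimethylaminopyridine, cat.), CH2Cl2, 0 °C
Reagents that add atoms: none
Why: Acylation of the secondary C9 hydroxyl; the tertiary C5 hydroxyl does not react, and the acetate is the two-carbon unit that becomes C11–C12.

Step 10
Reactants: 16 9α-acetoxy-5β-hydroxy-7-en-6-one
Product: 17 5β,6β-diol 9α-acetate
Conditions: NaBH4, CeCl3·7H2O, MeOH, −78 °C
Reagents that add atoms: none
Why: Luche 1,2-reduction of the enone; hydride adds anti to the C5–C4 bond, which stands perpendicular to the carbonyl plane, that is from the outer face, and sets the 6β carbinol. The hindered bridging ketone and the acetate are not reduced at −78 °C.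

Step 11
Reactants: 17 5β,6β-diol 9α-acetate; 18 isobutyric anhydride
Product: 19 6β-isobutyrate 9α-acetate
Conditions: DMAP (cat.), Et3N, CH2Cl2, rt
Reagents that add atoms: none
Why: DMAP-catalysed esterification of the allylic secondary C6 hydroxyl; the tertiary C5 hydroxyl stays free, and the trans arrangement of the two oxygens disfavours acyl migration.

Step 12
Reactants: 19 6β-isobutyrate 9α-acetate
Product: 22 7α-(carboxymethyl)-8-ene acid, via silyl ketene acetal 20 (not isolated), via trimethylsilyl ester 21 (not isolated)
Conditions: LiN(SiMe3)2 (2.3 equiv), Me3SiCl, Et3N, THF, −78 → 50 °C; aq HCl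
Reagents that add atoms: chlorotrimethylsilane, C[Si](C)(C)Cl (silyl groups of 20 and 21 only)
Why: Ireland–Claisen rearrangement: the acetate CH3 is deprotonated much faster than the tertiary C–H of the isobutyrate, and the enolate and the C5 alkoxide are trapped by the chlorosilane. The [3,3] shift forms C7–C11 on the face from which the C9–O bond leaves, so 7α is relayed suprafacially from 9α and the olefin moves to C8=C9; acid work-up frees the acid and the C5 hydroxyl.

Step 13
Reactants: 22 7α-(carboxymethyl)-8-ene acid
Product: 24 9α-hydroxy-8β,12-lactone, via epoxy acid 23 (not isolated)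
Conditions: mCPBA, CH2Cl2, 0 °C → rt; then PPTS (pyridinium 4-toluenesulfonate, cat.)
Reagents that add atoms: 3-chloroperbenzoic acid, OOC(=O)c1cccc(Cl)c1
Why: Prilezhaev epoxidation of C8=C9 from the outer face (C1 again covers the inner face at C9; the C7 side chain is expected to sit pseudo-equatorial), then 5-exo opening of the epoxide at C8 by the carboxyl group with inversion. This gives the trans-fused 8β,12-lactone and leaves the epoxide oxygen as the 9α hydroxyl; attack at the neopentylic C9 is disfavoured.

Step 14
Reactants: 24 9α-hydroxy-8β,12-lactone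
Product: 25 9α-triethylsilyl ether
Conditions: Et3SiCl, imidazole, DMF, 0 °C → rt
Reagents that add atoms: chlorotriethylsilane, CC[Si](Cl)(CC)CC
Why: Silylation of the secondary C9 hydroxyl; the tertiary C5 hydroxyl is not silylated by the chlorosilane and is needed free for steps 16 and 17.

Step 15
Reactants: 25 9α-triethylsilyl ether; 26 N,N-dimethylmethyleneiminium iodide
Product: 28 11-(dimethylaminomethyl) lactone, via dilithium alkoxide enolate 27 (not isolated)
Conditions: LiN(i-Pr)2 (2.2 equiv), THF, −78 °C; then 26, −78 → 0 °C; H2O
Reagents that add atoms: none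
Why: Mannich aminomethylation of the lactone enolate with the preformed iminium salt; the first equivalent of base takes the C5 hydroxyl, the second the lactone α-CH2, which is more acidic and less hindered than the isobutyrate methine. The amine is the protected form of the exocyclic methylene.

Step 16
Reactants: 28 11-(dimethylaminomethyl) lactone
Product: 29 5β,14-diol
Conditions: Zn(BH4)2, Et2O, 0 °C
Reagents that add atoms: none
Why: Chelation-assisted reduction of the α-hydroxy ketone: models place the C5 hydroxyl and the C14 carbonyl syn-periplanar, so zinc binds both and activates the hindered bridging ketone. Lactone, ester and silyl ether are inert to this reagent.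

Step 17
Reactants: 29 5β,14-diol
Product: 30 ten-membered 5-ketone 14-aldehyde
Conditions: NaIO4, THF/pH 7 buffer, 0 °C → rt
Reagents that add atoms: none
Why: Malaprade glycol cleavage: the gauche tertiary–secondary diol forms the cyclic periodate ester and the C5–C14 bond breaks. This opens the bicycle to the ten-membered ring, makes C5 the ketone and leaves C14 as an aldehyde on C10; no other free vicinal diol is present.

Step 18
Reactants: 30 ten-membered 5-ketone 14-aldehyde
Product: 31 14-alcohol
Conditions: NaBH4, MeOH/THF, −78 °C
Reagents that add atoms: none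
Why: Chemoselective hydride reduction: the aldehyde is reduced at −78 °C, the doubly α-branched C5 ketone and the esters are not.

Step 19
Reactants: 31 14-alcohol
Product: 32 14-iodide
Conditions: I2, PPh3, imidazole, toluene, 60 °C
Reagents that add atoms: iodine, II
Why: Appel-type iodination of the only free hydroxyl; the neopentyl position needs warming, and imidazole buffers the acid.

Step 20
Reactants: 32 14-iodide
Product: 33 10α-methyl compound (C14 = CH3)
Conditions: Bu3SnH, AIBN (azobisisobutyronitrile, cat.), toluene, 80 °C
Reagents that add atoms: none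
Why: Radical chain dehalogenation; the primary C14 radical abstracts hydrogen from the stannane. No enoate is present yet, which is why C14 is finished before the methylene and the angelate are in place.

Step 21
Reactants: 33 10α-methyl compound
Product: 35 α-methylene lactone 9α-triethylsilyl ether, via trimethylammonium iodide 34 (not isolated)
Conditions: MeI, MeCN, rt; then aq NaHCO3, EtOAc
Reagents that add atoms: iodomethane, CI (methyl group of 34 only)
Why: Exhaustive methylation of the amine and Hofmann-type (E1cB) elimination of trimethylamine under bicarbonate give the α-methylene lactone without strong base, so the C4 and C6 centres next to the ketone are not endangered.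

Step 22
Reactants: 35 α-methylene lactone 9α-triethylsilyl ether
Product: 36 9α-alcohol
Conditions: HF·pyridine, pyridine/THF, 0 °C
Reagents that add atoms: none
Why: Fluoride cleavage of the triethylsilyl ether under buffered conditions that the enoate, the ketone and the benzyl-type ethers tolerate.

Step 23
Reactants: 36 9α-alcohol; 37 angelic acid
Product: 39 9α-angelate 2,10-bis(4-methoxybenzyl) ether, via mixed anhydride 38 (not isolated)
Conditions: 2,4,6-Cl3C6H2COCl, Et3N, toluene, rt; then 36, 80 °C
Reagents that add atoms: 2,4,6-trichlorobenzoyl chloride, O=C(Cl)c1c(Cl)cc(Cl)cc1Cl (aroyl group of 38 only)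
Why: Yamaguchi-type esterification through the mixed anhydride; heating in toluene without a nucleophilic catalyst is the usual way to make angelates, because it avoids the addition–elimination path that isomerises them to tiglates. Only the secondary C9 hydroxyl is free.

Step 24
Reactants: 39 9α-angelate 2,10-bis(4-methoxybenzyl) ether
Product: 40 target
Conditions: DDQ (2,3-dichloro-5,6-dicyano-1,4-benzoquinone), CH2Cl2/pH 7 buffer, 0 °C → rt
Reagents that add atoms: none
Why: Oxidative cleavage of both 4-methoxybenzyl ethers (benzylic hydride abstraction, then hydrolysis of the oxocarbenium ions) under buffered conditions that leave the enoates, the ketone and the tertiary alcohol untouched.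

## Compound list

1 | tropolone | O=C1C=CC=CC=C1O | starting material
2 | 4-methoxybenzyl chloride | COc1ccc(CCl)cc1 | starting material
3 | 2-[(4-methoxybenzyl)oxy]cyclohepta-2,4,6-trien-1-one | O=C1C=CC=CC=C1OCc2ccc(OC)cc2 | intermediate
4 | (E)-pent-3-en-2-one | C/C=C/C(C)=O | starting material
5 | (E)-2-(tert-butyldimethylsilyloxy)penta-1,3-diene | C=C(O[Si](C)(C)C(C)(C)C)/C=C/C | intermediate
6 | (1S,6R,7S)-9-(tert-butyldimethylsilyloxy)-1-[(4-methoxybenzyl)oxy]-7-methylbicyclo[4.4.1]undeca-2,4,8-trien-11-one | COc1ccc(CO[C@@]23CC(O[Si](C)(C)C(C)(C)C)=C[C@H](C)[C@@H](C=CC=C2)C3=O)cc1 | intermediate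
7 | bicyclic 2,14-dione (10β-OPMB, 4α-CH3, 6,8-diene) | COc1ccc(CO[C@@]23CC(=O)C[C@H](C)[C@@H](C=CC=C2)C3=O)cc1 | intermediate
8 | 2β-hydroxy-14-ketone | COc1ccc(CO[C@@]23C[C@@H](O)C[C@H](C)[C@@H](C=CC=C2)C3=O)cc1 | intermediate
9 | 2β,10β-bis(4-methoxybenzyl) ether | COc1ccc(CO[C@@]23C[C@@H](OCc4ccc(OC)cc4)C[C@H](C)[C@@H](C=CC=C2)C3=O)cc1 | intermediate
10 | 6α,9α-endoperoxide of 9 | COc1ccc(CO[C@@]23C[C@@H](OCc4ccc(OC)cc4)C[C@H](C)[C@@H]([C@H]5C=C[C@@H]2OO5)C3=O)cc1 | intermediate (not isolated)
11 | 9α-hydroxy-7-en-6-one | COc1ccc(CO[C@@]23C[C@@H](OCc4ccc(OC)cc4)C[C@H](C)[C@@H](C(=O)C=C[C@@H]2O)C3=O)cc1 | intermediate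
12 | 6,9α-bis(trimethylsilyloxy)-5(6),7-diene (bridgehead dienol ether, cis in the seven-membered ring) | COc1ccc(CO[C@@]23C[C@@H](OCc4ccc(OC)cc4)C[C@H](C)C(=C(O[Si](C)(C)C)C=C[C@@H]2O[Si](C)(C)C)C3=O)cc1 | intermediate (not isolated)
13 | 5β,9α-bis(trimethylsilyloxy)-7-en-6-one | COc1ccc(CO[C@@]23C[C@@H](OCc4ccc(OC)cc4)C[C@H](C)[C@@](O[Si](C)(C)C)(C(=O)C=C[C@@H]2O[Si](C)(C)C)C3=O)cc1 | intermediate (not isolated)
14 | 5β,9α-dihydroxy-7-en-6-one | COc1ccc(CO[C@@]23C[C@@H](OCc4ccc(OC)cc4)C[C@H](C)[C@@](O)(C(=O)C=C[C@@H]2O)C3=O)cc1 | intermediate
15 | acetic anhydride | CC(=O)OC(C)=O | starting material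
16 | 9α-acetoxy-5β-hydroxy-7-en-6-one | COc1ccc(CO[C@@]23C[C@@H](OCc4ccc(OC)cc4)C[C@H](C)[C@@](O)(C(=O)C=C[C@@H]2OC(C)=O)C3=O)cc1 | intermediate
17 | 5β,6β-diol 9α-acetate | COc1ccc(CO[C@@]23C[C@@H](OCc4ccc(OC)cc4)C[C@H](C)[C@@](O)([C@@H](O)C=C[C@@H]2OC(C)=O)C3=O)cc1 | intermediate
18 | isobutyric anhydride | CC(C)C(=O)OC(=O)C(C)C | starting material
19 | 6β-isobutyrate 9α-acetate | COc1ccc(CO[C@@]23C[C@@H](OCc4ccc(OC)cc4)C[C@H](C)[C@@](O)([C@@H](OC(=O)C(C)C)C=C[C@@H]2OC(C)=O)C3=O)cc1 | intermediate
20 | silyl ketene acetal of 19 (5β-OSiMe3) | COc1ccc(CO[C@@]23C[C@@H](OCc4ccc(OC)cc4)C[C@H](C)[C@@](O[Si](C)(C)C)([C@@H](OC(=O)C(C)C)C=C[C@@H]2OC(=C)O[Si](C)(C)C)C3=O)cc1 | intermediate (not isolated)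
21 | trimethylsilyl ester of the rearranged acid (7α-CH2CO2SiMe3, 8-ene, 5β-OSiMe3) | COc1ccc(CO[C@@]23C[C@@H](OCc4ccc(OC)cc4)C[C@H](C)[C@@](O[Si](C)(C)C)([C@@H](OC(=O)C(C)C)[C@H](CC(=O)O[Si](C)(C)C)C=C2)C3=O)cc1 | intermediate (not isolated)
22 | 7α-(carboxymethyl)-8-ene acid | COc1ccc(CO[C@@]23C[C@@H](OCc4ccc(OC)cc4)C[C@H](C)[C@@](O)([C@@H](OC(=O)C(C)C)[C@H](CC(=O)O)C=C2)C3=O)cc1 | intermediate
23 | 8α,9α-epoxy acid | COc1ccc(CO[C@@]23C[C@@H](OCc4ccc(OC)cc4)C[C@H](C)[C@@](O)([C@@H](OC(=O)C(C)C)[C@H](CC(=O)O)[C@@H]5O[C@@H]52)C3=O)cc1 | intermediate (not isolated)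
24 | 9α-hydroxy-8β,12-lactone | COc1ccc(CO[C@@]23C[C@@H](OCc4ccc(OC)cc4)C[C@H](C)[C@@](O)([C@@H](OC(=O)C(C)C)[C@H]5[C@@H](OC(=O)C5)[C@@H]2O)C3=O)cc1 | intermediate
25 | 9α-triethylsilyl ether | COc1ccc(CO[C@@]23C[C@@H](OCc4ccc(OC)cc4)C[C@H](C)[C@@](O)([C@@H](OC(=O)C(C)C)[C@H]5[C@@H](OC(=O)C5)[C@@H]2O[Si](CC)(CC)CC)C3=O)cc1 | intermediate
26 | N,N-dimethylmethyleneiminium iodide | C=[N+](C)C.[I-] | starting material
27 | dilithium C5 alkoxide lactone enolate of 25 | COc1ccc(CO[C@@]23C[C@@H](OCc4ccc(OC)cc4)C[C@H](C)[C@@]([O-])([C@@H](OC(=O)C(C)C)[C@H]5[C@@H](OC([O-])=C5)[C@@H]2O[Si](CC)(CC)CC)C3=O)cc1.[Li+].[Li+] | intermediate (not isolated)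
28 | 11-(dimethylaminomethyl) lactone (C11 epimers) | COc1ccc(CO[C@@]23C[C@@H](OCc4ccc(OC)cc4)C[C@H](C)[C@@](O)([C@@H](OC(=O)C(C)C)[C@H]5[C@@H](OC(=O)C5CN(C)C)[C@@H]2O[Si](CC)(CC)CC)C3=O)cc1 | intermediate
29 | 5β,14-diol (C14 epimers) | COc1ccc(CO[C@@]23C[C@@H](OCc4ccc(OC)cc4)C[C@H](C)[C@@](O)([C@@H](OC(=O)C(C)C)[C@H]5[C@@H](OC(=O)C5CN(C)C)[C@@H]2O[Si](CC)(CC)CC)C3O)cc1 | intermediate
30 | ten-membered 5-ketone 14-aldehyde | COc1ccc(CO[C@@]2(C=O)C[C@@H](OCc3ccc(OC)cc3)C[C@H](C)C(=O)[C@@H](OC(=O)C(C)C)[C@H]4[C@@H](OC(=O)C4CN(C)C)[C@@H]2O[Si](CC)(CC)CC)cc1 | intermediate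
31 | 14-alcohol | COc1ccc(CO[C@@]2(CO)C[C@@H](OCc3ccc(OC)cc3)C[C@H](C)C(=O)[C@@H](OC(=O)C(C)C)[C@H]4[C@@H](OC(=O)C4CN(C)C)[C@@H]2O[Si](CC)(CC)CC)cc1 | intermediate
32 | 14-iodide | COc1ccc(CO[C@@]2(CI)C[C@@H](OCc3ccc(OC)cc3)C[C@H](C)C(=O)[C@@H](OC(=O)C(C)C)[C@H]4[C@@H](OC(=O)C4CN(C)C)[C@@H]2O[Si](CC)(CC)CC)cc1 | intermediate
33 | 10α-methyl compound | COc1ccc(CO[C@@]2(C)C[C@@H](OCc3ccc(OC)cc3)C[C@H](C)C(=O)[C@@H](OC(=O)C(C)C)[C@H]4[C@@H](OC(=O)C4CN(C)C)[C@@H]2O[Si](CC)(CC)CC)cc1 | intermediate
34 | trimethylammonium iodide of 33 | COc1ccc(CO[C@@]2(C)C[C@@H](OCc3ccc(OC)cc3)C[C@H](C)C(=O)[C@@H](OC(=O)C(C)C)[C@H]4[C@@H](OC(=O)C4C[N+](C)(C)C)[C@@H]2O[Si](CC)(CC)CC)cc1.[I-] | intermediate (not isolated)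
35 | α-methylene lactone 9α-triethylsilyl ether | COc1ccc(CO[C@@]2(C)C[C@@H](OCc3ccc(OC)cc3)C[C@H](C)C(=O)[C@@H](OC(=O)C(C)C)[C@H]4[C@@H](OC(=O)C4=C)[C@@H]2O[Si](CC)(CC)CC)cc1 | intermediate
36 | 9α-alcohol | COc1ccc(CO[C@@]2(C)C[C@@H](OCc3ccc(OC)cc3)C[C@H](C)C(=O)[C@@H](OC(=O)C(C)C)[C@H]4[C@@H](OC(=O)C4=C)[C@@H]2O)cc1 | intermediate
37 | angelic acid ((Z)-2-methylbut-2-enoic acid) | C/C=C(/C)C(=O)O | starting material
38 | angelic 2,4,6-trichlorobenzoic anhydride | C/C=C(/C)C(=O)OC(=O)c1c(Cl)cc(Cl)cc1Cl | intermediate (not isolated)
39 | 9α-angelate 2,10-bis(4-methoxybenzyl) ether of the target | COc1ccc(CO[C@@]2(C)C[C@@H](OCc3ccc(OC)cc3)C[C@H](C)C(=O)[C@@H](OC(=O)C(C)C)[C@H]4[C@@H](OC(=O)C4=C)[C@@H]2OC(=O)/C(C)=C\C)cc1 | intermediate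
40 | target | C=C1C(=O)O[C@@H]2[C@@H]1[C@H](OC(=O)C(C)C)C(=O)[C@@H](C)C[C@H](O)C[C@](C)(O)[C@H]2OC(=O)/C(C)=C\C | target

## Step count and least certain steps

Total step count: 24. Longest linear sequence: 23 steps (1 to 40 through steps 1 and 3–24; step 2 is a one-step branch).

**Step 3 (key step, proposed new method).** The tropone may react as a four-electron or eight-electron partner with the enol ether double bond, or stop at a Mukaiyama–Michael adduct. The diene may bond the other way round, or the catalyst may discriminate the faces poorly. Fallback, from 3 and 5: heating the partners without catalyst (toluene, 110 °C) uses the known thermal exo-selective [6+4] mode of tropones with 2-silyloxydienes. It would give the racemate, that is 6 together with its mirror image ent-6 F1. Preparative chromatography on a chiral stationary phase would separate them, and the route is rejoined at 6.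

**Step 8.** Enolisation toward the bridgehead may be slow, so that the enone silylates through its γ-position (C9) instead and oxidation occurs at the wrong carbon. Fallback, from 11: α′-acetoxylation of the enone with Mn(OAc)3 in refluxing benzene, a known oxidation of enones through the trivalent-manganese enolate, would give the 5β-acetoxy enone F2. Mild methanolysis (catalytic K2CO3, MeOH, 0 °C) of this doubly activated tertiary acetate returns to 14.

**Step 13.** The peracid may attack the inner face if the C7 side chain turns pseudo-axial, which would lead to a cis-fused lactone epimeric at C8 and C9, or the trans lactone closure may be slow. Fallback, from 22: a hydroxyl-directed epoxidation (VO(acac)2, t-BuOOH, CH2Cl2) in which the tertiary C5 hydroxyl, which leans toward the outer face, delivers the oxidant to that face of C8=C9. It leads to the same epoxy acid 23 and on to 24; new compounds: none F0.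

**Step 7.** Oxygen may add in part to the inner face, or the amine may remove H9 and give the C9 ketone. Fallback, from 10: reduction of the endoperoxide with zinc in acetic acid to the cis-6α,9α-enediol F3, then oxidation of the more accessible allylic C6 hydroxyl with MnO2, would give 11 whichever hydrogen the amine prefers. This does not correct a wrong face.

**Step 12.** The isobutyrate may be enolised as well (and undergo its own rearrangement toward C8), or the C5 alkoxide next to the bridging ketone may undergo an α-ketol shift before it is silylated. Fallback, from 14: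
- acylation of the C9 hydroxyl with bromoacetyl bromide (pyridine) to the bromoacetate F4;
- Luche reduction to the diol F5;
- isobutyrylation to F6;
- a Reformatsky–Claisen rearrangement (zinc dust, Me3SiCl, THF, reflux), which forms the ester enolate site-specifically by zinc insertion into the C–Br bond with no base present; aqueous work-up returns to acid 22.

**Step 5.** Hydride may enter from the inner face if the saturated bridge adopts another conformation, giving the C2 epimer. Fallback, from 7: the 2α-alcohol F7 so formed would be inverted by a Mitsunobu reaction (4-nitrobenzoic acid, PPh3, diisopropyl azodicarboxylate) to the 2β-(4-nitrobenzoate) F8, and methanolysis (K2CO3, MeOH) would give 8.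

## Further compounds

F1 | step 3 | ent-6, (1R,6S,7R)-9-(tert-butyldimethylsilyloxy)-1-[(4-methoxybenzyl)oxy]-7-methylbicyclo[4.4.1]undeca-2,4,8-trien-11-one | COc1ccc(CO[C@]23CC(O[Si](C)(C)C(C)(C)C)=C[C@@H](C)[C@H](C=CC=C2)C3=O)cc1
F2 | step 8 | 5β-acetoxy-9α-hydroxy-7-en-6-one | COc1ccc(CO[C@@]23C[C@@H](OCc4ccc(OC)cc4)C[C@H](C)[C@@](OC(C)=O)(C(=O)C=C[C@@H]2O)C3=O)cc1
F0 | step 13 | none | none
F3 | step 7 | cis-6α,9α-enediol | COc1ccc(CO[C@@]23C[C@@H](OCc4ccc(OC)cc4)C[C@H](C)[C@@H]([C@H](O)C=C[C@@H]2O)C3=O)cc1
F4 | step 12 | 9α-bromoacetoxy-5β-hydroxy-7-en-6-one | COc1ccc(CO[C@@]23C[C@@H](OCc4ccc(OC)cc4)C[C@H](C)[C@@](O)(C(=O)C=C[C@@H]2OC(=O)CBr)C3=O)cc1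
F5 | step 12 | 5β,6β-diol 9α-bromoacetate | COc1ccc(CO[C@@]23C[C@@H](OCc4ccc(OC)cc4)C[C@H](C)[C@@](O)([C@@H](O)C=C[C@@H]2OC(=O)CBr)C3=O)cc1
F6 | step 12 | 6β-isobutyrate 9α-bromoacetate | COc1ccc(CO[C@@]23C[C@@H](OCc4ccc(OC)cc4)C[C@H](C)[C@@](O)([C@@H](OC(=O)C(C)C)C=C[C@@H]2OC(=O)CBr)C3=O)cc1
F7 | step 5 | 2α-hydroxy-14-ketone (C2 epimer of 8) | COc1ccc(CO[C@@]23C[C@H](O)C[C@H](C)[C@@H](C=CC=C2)C3=O)cc1
F8 | step 5 | 2β-(4-nitrobenzoate) of 8 | COc1ccc(CO[C@@]23C[C@@H](OC(=O)c4ccc(cc4)[N+](=O)[O-])C[C@H](C)[C@@H](C=CC=C2)C3=O)cc1
A1 | alternative 1 | ten-membered C6 allylic alcohol with C5 exocyclic methylene (C9/C10 acetonide, C2 silyl ether, saturated lactone) | C=C1[C@@H](C)C[C@H](O[Si](C)(C)C(C)(C)C)C[C@]2(C)OC(C)(C)O[C@H]2[C@@H]3OC(=O)C[C@H]3[C@@H]1O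
A2 | alternative 1 | open-chain C5 alkenyl iodide C6 aldehyde | C=C(I)[C@@H](C)C[C@H](O[Si](C)(C)C(C)(C)C)C[C@]1(C)OC(C)(C)O[C@H]1[C@@H]2OC(=O)C[C@H]2C=O
A3 | alternative 2 | ten-membered C5 ketone with (E)-C1=C10 olefin and C2 4-methoxybenzyl ether | C/C1=C\[C@@H](OCc3ccc(OC)cc3)C[C@H](C)C(=O)[C@@H](OCOC)[C@H](C(=C)CO[Si](C)(C)C(C)(C)C)[C@H]2OC(C)(C)O[C@H]12
A4 | alternative 2 | 1,2-dialkenylcyclohexanol (C5 carbinol with isopropenyl, C10 with methyl and (E)-2-(4-methoxybenzyloxy)vinyl; C5 and C10 drawn as a chair transition state requires) | C=C(C)[C@]1(O)[C@@H](OCOC)[C@H](C(=C)CO[Si](C)(C)C(C)(C)C)[C@H]2OC(C)(C)O[C@@H]2[C@@]1(C)/C=C/OCc3ccc(OC)cc3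
A5 | alternative 3 | ten-membered 9,10-diol (C5 methylene, C6 isobutyrate, C8 and C12 4-methoxybenzyl ethers, C2 silyl ether) | C[C@]1(O)C[C@@H](O[Si](C)(C)C(C)(C)C)C[C@H](C)C(=C)[C@@H](OC(=O)C(C)C)[C@H](C(=C)COCc2ccc(OC)cc2)[C@@H](OCc2ccc(OC)cc2)[C@@H]1O
A6 | alternative 3 | open-chain C10 methyl ketone C9 aldehyde | CC(=O)C[C@@H](O[Si](C)(C)C(C)(C)C)C[C@H](C)C(=C)[C@@H](OC(=O)C(C)C)[C@H](C(=C)COCc1ccc(OC)cc1)[C@@H](OCc1ccc(OC)cc1)C=O
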